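## Retrosynthetic overview

- **Feature:** in the six-membered ring, C4 with its methyl group lies between the C3 carbonyl and the oxirane CH C5, exactly as the α-carbon of a 2-methylcyclohex-2-enone. Removing this one carbon leaves a trans-2-oxy-3-alkenylcyclopentanone built from C3, C2, C1, C6 and C5.
- **End game:** the hydroperoxide comes from a Schenck ene reaction on a 4-methylpent-3-enoyl chain. The C7–C(O) bond comes from a Nozaki–Hiyama–Kishi coupling of a C7 alkenyl iodide (unmasked from a vinylsilane) with 4-methylpent-3-enal. The oxirane comes from hydroxyl-directed epoxidation of the C3 allylic alcohol, and the isovalerate from acylation of the C2 hydroxyl.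
- **Key disconnection:** C3–C4 and C4–C5, by addition of chloro(methyl)carbene to the cyclopentanone silyl enol ether and opening of the chlorocyclopropane.
- **Cyclopentanone:** asymmetric conjugate addition of the 1-silylvinyl group to cyclopentenone sets C1, Rubottom oxidation sets C2, and kinetic enol silylation places the enol ether towards C5.
- **Ring order:** the five-membered ring is bought, the six-membered ring is made by expansion in step 5, and the oxirane is closed in step 10.

Key step: step 5

Numbering used throughout: C1 (side-chain CH), C2 (ester CH), C3 (C=O), C4 (C–CH3), C5 (oxirane CH), C6 (CH2), C7 (side-chain carbon on C1). In this numbering the target is 1S,2S,4S,5S, with the oxirane cis to the side chain and trans to the ester. The CIP letter at C1 changes along the route only because the priority of C7 changes (Si or I versus C).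

## Route

Step 1
Reactants: 1 cyclopent-2-en-1-one; 2 (1-bromovinyl)trimethylsilane
Product: 5 (R)-trimethyl({3-[1-(trimethylsilyl)ethenyl]cyclopent-1-en-1-yl}oxy)silane, via Grignard reagent 3 (not isolated), via magnesium enolate 4 (not isolated)
Conditions: 2, Mg, THF, 45 °C; then 1, CuBr·SMe2 (5 mol%), Josiphos-type ferrocenyl diphosphine (6 mol%), t-BuOMe, −78 °C; then TMSCl, Et3N, DMPU, −78 → 0 °C
Reagents that add atoms: chlorotrimethylsilane, C[Si](C)(C)Cl
Why: Copper(I)-catalysed asymmetric conjugate addition of a Grignard reagent to a cyclic enone followed by O-silylation of the regiodefined magnesium enolate; the chiral copper–diphosphine complex selects the enone face so that C1 is formed R (the ligand enantiomer being chosen accordingly), and the trapping fixes the enol double bond between C3 and C2 for step 2.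

Step 2
Reactants: 5 (R)-trimethyl({3-[1-(trimethylsilyl)ethenyl]cyclopent-1-en-1-yl}oxy)silane
Product: 8 (2S,3R)-2-hydroxy-3-[1-(trimethylsilyl)ethenyl]cyclopentan-1-one, via siloxy epoxide 6 (not isolated), via trimethylsilyloxy ketone 7 (not isolated)
Conditions: mCPBA (1.05 equiv), NaHCO3, CH2Cl2, −20 → 0 °C; then citric acid, MeOH, 0 °C
Reagents that add atoms: meta-chloroperoxybenzoic acid, O=C(OO)c1cccc(Cl)c1
Why: Rubottom oxidation, in which the peracid epoxidises the electron-rich enol ether (far faster than the vinylsilane) on the face anti to the adjacent C1 substituent and silyl migration with opening of the siloxy epoxide, then methanolysis, should give the trans 2-hydroxy ketone (2S).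

Step 3
Reactants: 8 (2S,3R)-2-hydroxy-3-[1-(trimethylsilyl)ethenyl]cyclopentan-1-one
Product: 9 (2S,3R)-2-(tert-butyldimethylsilyloxy)-3-[1-(trimethylsilyl)ethenyl]cyclopentan-1-one
Conditions: TBSCl, imidazole, DMF, 0 °C → rt
Reagents that add atoms: tert-butyldimethylsilyl chloride, CC(C)(C)[Si](C)(C)Cl
Why: Standard silylation of a secondary alcohol, giving a bulky ether that survives LDA, butyllithium and the thermal ring opening and that shields the C2 hydrogen from deprotonation.

Step 4
Reactants: 9 (2S,3R)-2-(tert-butyldimethylsilyloxy)-3-[1-(trimethylsilyl)ethenyl]cyclopentan-1-one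
Product: 11 (4R,5S)-1,5-bis(tert-butyldimethylsilyloxy)-4-[1-(trimethylsilyl)ethenyl]cyclopent-1-ene, via lithium enolate 10 (not isolated)
Conditions: LDA, THF, −78 °C; then TBSOTf, −78 °C; Et3N quench
Reagents that add atoms: tert-butyldimethylsilyl trifluoromethanesulfonate, CC(C)(C)[Si](C)(C)OS(=O)(=O)C(F)(F)F
Why: Kinetic enolisation with LDA removes a proton from the unhindered C5 methylene and not from the silyloxy-bearing C2, and O-silylation of the lithium enolate by the silyl triflate should give the C3=C5 enol ether without touching the C1 or C2 stereocentres.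

Step 5
Reactants: 11 (4R,5S)-1,5-bis(tert-butyldimethylsilyloxy)-4-[1-(trimethylsilyl)ethenyl]cyclopent-1-ene; 12 1,1-dichloroethane
Product: 15 (5R,6S)-6-(tert-butyldimethylsilyloxy)-2-methyl-5-[1-(trimethylsilyl)ethenyl]cyclohex-2-en-1-one, via lithium carbenoid 13 (not isolated), via chlorocyclopropane 14 (not isolated)
Conditions: 12 (4 equiv), n-BuLi (3 equiv, slow addition), Et2O, −40 → −20 °C; aq. NH4Cl; then PhMe, Et3N, 110 °C
Reagents that add atoms: none
Why: Butyllithium deprotonates 1,1-dichloroethane and carbenoid 13 transfers chloro(methyl)carbene to the C3=C5 enol ether double bond, the most electron-rich π bond present, in a [2+1] addition that makes C3–C4 and C4–C5 and gives siloxy chlorocyclopropane 14. On heating, the epimer with chlorine endo (cis to the five-membered ring) ionises with concerted disrotatory cleavage of the C3–C5 fusion bond, a two-electron cyclopropyl-to-allyl electrocyclic opening, so the six-membered ring arises by ring expansion and not by an end-to-end closure. Chloride then takes the silyl group from the 2-siloxyallyl cation, leaving the C3 ketone conjugated with the C4=C5 alkene and the methyl group already on C4. This is the known halocarbene one-carbon homologation of cyclic silyl enol ethers to 2-substituted cycloalk-2-enones. No stereocentre is created and C1 and C2 are not involved, the trans silyl ether at C2 being the more stable epimer should the basic thermolysis equilibrate it. The step needs the enol ether to outcompete the hindered, less nucleophilic vinylsilane for the electrophilic carbene, the site of insertion is fixed by the enol ether position set in step 4, and butyllithium is quenched before the thermolysis so that it cannot add to the enone.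

Step 6
Reactants: 15 (5R,6S)-6-(tert-butyldimethylsilyloxy)-2-methyl-5-[1-(trimethylsilyl)ethenyl]cyclohex-2-en-1-one
Product: 16 (5R,6S)-6-(tert-butyldimethylsilyloxy)-5-(1-iodoethenyl)-2-methylcyclohex-2-en-1-one
Conditions: NIS, MeCN/ClCH2CN (4:1), rt, dark
Reagents that add atoms: N-iodosuccinimide, O=C1CCC(=O)N1I
Why: Iododesilylation (ipso electrophilic substitution of a vinylsilane), in which iodonium attack on the 1,1-disubstituted alkene and loss of silicon from the β-silyl cation should give the 2-iodoalkene while the electron-poor enone alkene is left alone; it is placed here because the later epoxy alcohol would be at risk from the electrophile.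

Step 7
Reactants: 16 (5R,6S)-6-(tert-butyldimethylsilyloxy)-5-(1-iodoethenyl)-2-methylcyclohex-2-en-1-one
Product: 17 (5R,6S)-6-hydroxy-5-(1-iodoethenyl)-2-methylcyclohex-2-en-1-one
Conditions: HF·pyridine, pyridine, THF, 0 °C → rt
Reagents that add atoms: none
Why: Fluoride cleavage of the silyl ether under buffered, non-basic conditions, which should avoid enolisation of the α'-hydroxy enone and leave the alkenyl iodide intact.

Step 8
Reactants: 17 (5R,6S)-6-hydroxy-5-(1-iodoethenyl)-2-methylcyclohex-2-en-1-one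
Product: 18 (1S,6R)-6-(1-iodoethenyl)-3-methyl-2-oxocyclohex-3-en-1-yl 3-methylbutanoate
Conditions: isovaleric anhydride, DMAP (cat.), pyridine, CH2Cl2, 0 °C
Reagents that add atoms: 3-methylbutanoic anhydride, CC(C)CC(=O)OC(=O)CC(C)C
Why: DMAP-catalysed acylation of the secondary alcohol by the anhydride (nucleophilic catalysis), in which C2 keeps its configuration and any equilibration would favour the trans ester.

Step 9
Reactants: 18 (1S,6R)-6-(1-iodoethenyl)-3-methyl-2-oxocyclohex-3-en-1-yl 3-methylbutanoate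
Product: 19 (1S,2S,6R)-2-hydroxy-6-(1-iodoethenyl)-3-methylcyclohex-3-en-1-yl 3-methylbutanoate
Conditions: NaBH4, CeCl3·7H2O, MeOH, −78 °C; AcOH quench
Reagents that add atoms: none
Why: Luche 1,2-reduction, in which hydride adds axially to the half-chair that carries the C1 and C2 substituents equatorially (as carvone gives cis-carveol), so the C3 hydroxyl should form equatorial, trans to the C2 ester and cis to the C1 side chain, the low temperature suppressing ester reduction and acyl migration.

Step 10
Reactants: 19 (1S,2S,6R)-2-hydroxy-6-(1-iodoethenyl)-3-methylcyclohex-3-en-1-yl 3-methylbutanoate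
Product: 20 (1R,2R,3S,4R,6S)-2-hydroxy-4-(1-iodoethenyl)-1-methyl-7-oxabicyclo[4.1.0]heptan-3-yl 3-methylbutanoate
Conditions: VO(acac)2 (cat.), t-BuOOH (decane), CH2Cl2, 0 °C → rt
Reagents that add atoms: tert-butyl hydroperoxide, CC(C)(C)OO
Why: Vanadium-catalysed hydroxyl-directed epoxidation, in which the vanadate ester of the C3 alcohol delivers oxygen to the C4=C5 face syn to the hydroxyl and so sets C4 and C5 with the oxirane cis to the C1 side chain, the remote alkenyl iodide not being oxidised.

Step 11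
Reactants: 21 4-methylpent-3-en-1-ol
Product: 22 4-methylpent-3-enal
Conditions: Dess–Martin periodinane, NaHCO3, CH2Cl2, 0 °C → rt; used at once as a solution
Reagents that add atoms: none
Why: Dess–Martin oxidation of a homoallylic primary alcohol under bicarbonate buffer, which should avoid migration of the double bond into conjugation.

Step 12
Reactants: 20 (1R,2R,3S,4R,6S)-2-hydroxy-4-(1-iodoethenyl)-1-methyl-7-oxabicyclo[4.1.0]heptan-3-yl 3-methylbutanoate; 22 4-methylpent-3-enal (excess)
Product: 24 (1R,2R,3S,4S,6S)-2-hydroxy-4-(3-hydroxy-6-methylhepta-1,5-dien-2-yl)-1-methyl-7-oxabicyclo[4.1.0]heptan-3-yl 3-methylbutanoate (both epimers at the new side-chain carbinol), via alkenylchromium species 23 (not isolated)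
Conditions: CrCl2 (6 equiv), NiCl2 (1 mol%), DMSO, rt
Reagents that add atoms: none
Why: Nozaki–Hiyama–Kishi coupling, in which nickel-mediated activation of the alkenyl iodide and transmetallation give an alkenylchromium(III) species that adds chemoselectively to the aldehyde in the presence of the free hydroxyl, the ester and the oxirane; the new carbinol centre is uncontrolled and is removed in step 13, and C3 is kept as the alcohol here because chromium(II) would reduce an α,β-epoxy ketone.

Step 13
Reactants: 24 (1R,2R,3S,4S,6S)-2-hydroxy-4-(3-hydroxy-6-methylhepta-1,5-dien-2-yl)-1-methyl-7-oxabicyclo[4.1.0]heptan-3-yl 3-methylbutanoate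
Product: 25 (1S,3S,4S,6S)-1-methyl-4-(6-methyl-3-oxohepta-1,5-dien-2-yl)-2-oxo-7-oxabicyclo[4.1.0]heptan-3-yl 3-methylbutanoate
Conditions: Dess–Martin periodinane (3 equiv), NaHCO3, CH2Cl2, 0 °C → rt; rapid filtration through deactivated silica
Reagents that add atoms: none
Why: Dess–Martin oxidation of both secondary alcohols under buffered, non-basic conditions should give the epoxy ketone and the α-methylene ketone without opening the oxirane or moving the trisubstituted alkene into conjugation.

Step 14
Reactants: 25 (1S,3S,4S,6S)-1-methyl-4-(6-methyl-3-oxohepta-1,5-dien-2-yl)-2-oxo-7-oxabicyclo[4.1.0]heptan-3-yl 3-methylbutanoate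
Product: 26 (1S,3S,4S,6S)-4-[(4E)-6-hydroperoxy-6-methyl-3-oxohepta-1,4-dien-2-yl]-1-methyl-2-oxo-7-oxabicyclo[4.1.0]heptan-3-yl 3-methylbutanoate
Conditions: O2, tetraphenylporphyrin (cat.), visible light, CH2Cl2, −20 °C
Reagents that add atoms: dioxygen (as singlet oxygen), O=O
Why: Schenck ene reaction, in which singlet oxygen attacks only the electron-rich trisubstituted alkene and abstracts a hydrogen from the methylene activated by the adjacent carbonyl, so that oxygen ends on the dimethyl-substituted carbon and the double bond moves into conjugation with the E geometry that the ene transition state gives.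

## Compound list

1 | cyclopent-2-en-1-one | O=C1C=CCC1 | starting material
2 | (1-bromovinyl)trimethylsilane | C=C(Br)[Si](C)(C)C | starting material
3 | [1-(trimethylsilyl)ethenyl]magnesium bromide | C=C([Mg]Br)[Si](C)(C)C | intermediate
4 | bromomagnesium (R)-3-[1-(trimethylsilyl)ethenyl]cyclopent-1-en-1-olate | C=C([Si](C)(C)C)[C@@H]1CCC(O[Mg]Br)=C1 | intermediate
5 | (R)-trimethyl({3-[1-(trimethylsilyl)ethenyl]cyclopent-1-en-1-yl}oxy)silane | C=C([Si](C)(C)C)[C@@H]1CCC(O[Si](C)(C)C)=C1 | intermediate
6 | trimethyl({(4R)-4-[1-(trimethylsilyl)ethenyl]-6-oxabicyclo[3.1.0]hexan-1-yl}oxy)silane, oxirane trans to the alkenyl group | C=C([Si](C)(C)C)[C@@H]1CC[C@@]2(O[Si](C)(C)C)O[C@@H]12 | intermediate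
7 | (2S,3R)-2-(trimethylsilyloxy)-3-[1-(trimethylsilyl)ethenyl]cyclopentan-1-one | C=C([Si](C)(C)C)[C@@H]1CCC(=O)[C@H]1O[Si](C)(C)C | intermediate
8 | (2S,3R)-2-hydroxy-3-[1-(trimethylsilyl)ethenyl]cyclopentan-1-one | C=C([Si](C)(C)C)[C@@H]1CCC(=O)[C@H]1O | intermediate
9 | (2S,3R)-2-(tert-butyldimethylsilyloxy)-3-[1-(trimethylsilyl)ethenyl]cyclopentan-1-one | C=C([Si](C)(C)C)[C@@H]1CCC(=O)[C@H]1O[Si](C)(C)C(C)(C)C | intermediate
10 | lithium (4R,5S)-5-(tert-butyldimethylsilyloxy)-4-[1-(trimethylsilyl)ethenyl]cyclopent-1-en-1-olate | C=C([Si](C)(C)C)[C@@H]1CC=C(O[Li])[C@H]1O[Si](C)(C)C(C)(C)C | intermediate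
11 | (4R,5S)-1,5-bis(tert-butyldimethylsilyloxy)-4-[1-(trimethylsilyl)ethenyl]cyclopent-1-ene | C=C([Si](C)(C)C)[C@@H]1CC=C(O[Si](C)(C)C(C)(C)C)[C@H]1O[Si](C)(C)C(C)(C)C | intermediate
12 | 1,1-dichloroethane | CC(Cl)Cl | starting material
13 | 1,1-dichloroethyllithium | CC(Cl)(Cl)[Li] | intermediate
14 | (2S,3R)-1,2-bis(tert-butyldimethylsilyloxy)-6-chloro-6-methyl-3-[1-(trimethylsilyl)ethenyl]bicyclo[3.1.0]hexane, cyclopropane anti to the C2 silyloxy group, chlorine endo | C=C([Si](C)(C)C)[C@@H]1C[C@@H]2[C@](C)(Cl)[C@]2(O[Si](C)(C)C(C)(C)C)[C@H]1O[Si](C)(C)C(C)(C)C | intermediate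
15 | (5R,6S)-6-(tert-butyldimethylsilyloxy)-2-methyl-5-[1-(trimethylsilyl)ethenyl]cyclohex-2-en-1-one | C=C([Si](C)(C)C)[C@@H]1CC=C(C)C(=O)[C@H]1O[Si](C)(C)C(C)(C)C | intermediate
16 | (5R,6S)-6-(tert-butyldimethylsilyloxy)-5-(1-iodoethenyl)-2-methylcyclohex-2-en-1-one | C=C(I)[C@@H]1CC=C(C)C(=O)[C@H]1O[Si](C)(C)C(C)(C)C | intermediate
17 | (5R,6S)-6-hydroxy-5-(1-iodoethenyl)-2-methylcyclohex-2-en-1-one | C=C(I)[C@@H]1CC=C(C)C(=O)[C@H]1O | intermediate
18 | (1S,6R)-6-(1-iodoethenyl)-3-methyl-2-oxocyclohex-3-en-1-yl 3-methylbutanoate | C=C(I)[C@@H]1CC=C(C)C(=O)[C@H]1OC(=O)CC(C)C | intermediate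
19 | (1S,2S,6R)-2-hydroxy-6-(1-iodoethenyl)-3-methylcyclohex-3-en-1-yl 3-methylbutanoate | C=C(I)[C@@H]1CC=C(C)[C@H](O)[C@H]1OC(=O)CC(C)C | intermediate
20 | (1R,2R,3S,4R,6S)-2-hydroxy-4-(1-iodoethenyl)-1-methyl-7-oxabicyclo[4.1.0]heptan-3-yl 3-methylbutanoate | C=C(I)[C@@H]1C[C@@H]2O[C@]2(C)[C@H](O)[C@H]1OC(=O)CC(C)C | intermediate
21 | 4-methylpent-3-en-1-ol | CC(C)=CCCO | starting material
22 | 4-methylpent-3-enal | CC(C)=CCC=O | intermediate
23 | alkenylchromium(III) dichloride derived from 20 (chromium in place of iodine) | C=C([Cr](Cl)Cl)[C@@H]1C[C@@H]2O[C@]2(C)[C@H](O)[C@H]1OC(=O)CC(C)C | intermediate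
24 | (1R,2R,3S,4S,6S)-2-hydroxy-4-(3-hydroxy-6-methylhepta-1,5-dien-2-yl)-1-methyl-7-oxabicyclo[4.1.0]heptan-3-yl 3-methylbutanoate, both side-chain carbinol epimers | C=C(C(O)CC=C(C)C)[C@@H]1C[C@@H]2O[C@]2(C)[C@H](O)[C@H]1OC(=O)CC(C)C | intermediate
25 | (1S,3S,4S,6S)-1-methyl-4-(6-methyl-3-oxohepta-1,5-dien-2-yl)-2-oxo-7-oxabicyclo[4.1.0]heptan-3-yl 3-methylbutanoate | C=C(C(=O)CC=C(C)C)[C@@H]1C[C@@H]2O[C@]2(C)C(=O)[C@H]1OC(=O)CC(C)C | intermediate
26 | (1S,3S,4S,6S)-4-[(4E)-6-hydroperoxy-6-methyl-3-oxohepta-1,4-dien-2-yl]-1-methyl-2-oxo-7-oxabicyclo[4.1.0]heptan-3-yl 3-methylbutanoate (CNP0241468.1) | C=C(C(=O)/C=C/C(C)(C)OO)[C@@H]1C[C@@H]2O[C@]2(C)C(=O)[C@H]1OC(=O)CC(C)C | target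

## Step count and risks

Total step count: 14. Longest linear sequence: 13 (steps 1–10 and 12–14, from cyclopent-2-en-1-one); step 11 is a one-step side branch.

**Step 5 (carbene ring expansion).**
What may go wrong: the carbenoid may add with chlorine exo, and that epimer of 14 cannot undergo the disrotatory opening within the small bicycle, so it would persist or decompose on heating. Premature opening in the presence of butyllithium would also expose the enone to 1,2-addition. The endo epimer can be helped by silver ion if heat alone is slow.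
Fallback, setting out from 11 and returning at 15: dibromocarbene (CHBr3, KOt-Bu, pentane, −20 °C → rt) should give (2S,3R)-6,6-dibromo-1,2-bis(tert-butyldimethylsilyloxy)-3-[1-(trimethylsilyl)ethenyl]bicyclo[3.1.0]hexane F1, in which one bromine is endo whichever way the carbene adds. Warming in toluene with pyridine should open it to (5R,6S)-2-bromo-6-(tert-butyldimethylsilyloxy)-5-[1-(trimethylsilyl)ethenyl]cyclohex-2-en-1-one F2. The methyl group is then put on C4 by Stille coupling (Me4Sn, Pd(PPh3)4, CuI, NMP, 70 °C), which gives 15.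

**Step 14 (Schenck ene).**
What may go wrong: abstraction of a methyl hydrogen in place of the carbonyl-flanked methylene hydrogen, which places the hydroperoxide on the secondary carbon. Isomerisation of the β,γ-unsaturated ketone into conjugation before photooxygenation would have the same effect on material balance.
Fallback, setting out from 20 and returning at 26, with the peroxide brought in ready-made and the E-enone formed by olefination:
- Ring side: Nozaki–Hiyama–Kishi coupling of 20 with diethyl (2-oxoethyl)phosphonate (from its commercial diethyl acetal) should give (1R,2R,3S,4S,6S)-4-[4-(diethoxyphosphoryl)-3-hydroxybut-1-en-2-yl]-2-hydroxy-1-methyl-7-oxabicyclo[4.1.0]heptan-3-yl 3-methylbutanoate F3. Dess–Martin oxidation of both carbinols gives the β-keto phosphonate (1S,3S,4S,6S)-4-[4-(diethoxyphosphoryl)-3-oxobut-1-en-2-yl]-1-methyl-2-oxo-7-oxabicyclo[4.1.0]heptan-3-yl 3-methylbutanoate F4.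
- Peroxide side: 2-methylbut-3-en-2-ol with 50% H2O2 and catalytic H2SO4 gives 2-methylbut-3-en-2-yl hydroperoxide F5. 2-Methoxypropene with PPTS protects it as 3-[(2-methoxypropan-2-yl)peroxy]-3-methylbut-1-ene F6. Ozonolysis (O3, CH2Cl2, −78 °C; PPh3) gives 2-[(2-methoxypropan-2-yl)peroxy]-2-methylpropanal F7, which has no hydrogen on the peroxide-bearing carbon.
- Joining: Horner–Wadsworth–Emmons olefination of F4 with F7 (LiCl, i-Pr2NEt, MeCN) should give (1S,3S,4S,6S)-4-{(4E)-6-[(2-methoxypropan-2-yl)peroxy]-6-methyl-3-oxohepta-1,4-dien-2-yl}-1-methyl-2-oxo-7-oxabicyclo[4.1.0]heptan-3-yl 3-methylbutanoate F8. AcOH/THF/H2O removes the peroxyketal and gives 26.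

**Step 1 (asymmetric conjugate addition).**
What may go wrong: poor facial selectivity, or competing 1,2-addition, with the branched alkenyl Grignard reagent on the small, unhindered cyclopentenone.
Fallback, setting out from Grignard reagent 3 (made from 2) and returning at 9, with C1 set by substrate control:
- Copper-mediated addition of 3 (CuI, TMSCl, THF, −78 °C) to commercial (S)-4-(tert-butyldimethylsilyloxy)cyclopent-2-en-1-one F9 occurs trans to the silyloxy group and, after silyl trapping, gives (3S,4S)-4-(tert-butyldimethylsilyloxy)-1-(trimethylsilyloxy)-3-[1-(trimethylsilyl)ethenyl]cyclopent-1-ene F10.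
- Rubottom oxidation as in step 2 gives (2S,3S,4S)-4-(tert-butyldimethylsilyloxy)-2-hydroxy-3-[1-(trimethylsilyl)ethenyl]cyclopentan-1-one F11. TBSCl/imidazole gives (2S,3R,4S)-2,4-bis(tert-butyldimethylsilyloxy)-3-[1-(trimethylsilyl)ethenyl]cyclopentan-1-one F12.
- DBU (CH2Cl2, 0 °C) eliminates the β-silyloxy group to give (4R,5S)-5-(tert-butyldimethylsilyloxy)-4-[1-(trimethylsilyl)ethenyl]cyclopent-2-en-1-one F13. The elimination is stopped before the doubly allylic C1 hydrogen is removed.
- Conjugate reduction with Stryker's reagent ([(Ph3P)CuH]6, wet benzene, rt) gives 9.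

## Further compounds

F1 | step 5 | (2S,3R)-6,6-dibromo-1,2-bis(tert-butyldimethylsilyloxy)-3-[1-(trimethylsilyl)ethenyl]bicyclo[3.1.0]hexane | C=C([Si](C)(C)C)[C@@H]1C[C@@H]2C(Br)(Br)[C@]2(O[Si](C)(C)C(C)(C)C)[C@H]1O[Si](C)(C)C(C)(C)C
F2 | step 5 | (5R,6S)-2-bromo-6-(tert-butyldimethylsilyloxy)-5-[1-(trimethylsilyl)ethenyl]cyclohex-2-en-1-one | C=C([Si](C)(C)C)[C@@H]1CC=C(Br)C(=O)[C@H]1O[Si](C)(C)C(C)(C)C
F3 | step 14 | (1R,2R,3S,4S,6S)-4-[4-(diethoxyphosphoryl)-3-hydroxybut-1-en-2-yl]-2-hydroxy-1-methyl-7-oxabicyclo[4.1.0]heptan-3-yl 3-methylbutanoate | C=C(C(O)CP(=O)(OCC)OCC)[C@@H]1C[C@@H]2O[C@]2(C)[C@H](O)[C@H]1OC(=O)CC(C)C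
F4 | step 14 | (1S,3S,4S,6S)-4-[4-(diethoxyphosphoryl)-3-oxobut-1-en-2-yl]-1-methyl-2-oxo-7-oxabicyclo[4.1.0]heptan-3-yl 3-methylbutanoate | C=C(C(=O)CP(=O)(OCC)OCC)[C@@H]1C[C@@H]2O[C@]2(C)C(=O)[C@H]1OC(=O)CC(C)C
F5 | step 14 | 2-methylbut-3-en-2-yl hydroperoxide | C=CC(C)(C)OO
F6 | step 14 | 3-[(2-methoxypropan-2-yl)peroxy]-3-methylbut-1-ene | C=CC(C)(C)OOC(C)(C)OC
F7 | step 14 | 2-[(2-methoxypropan-2-yl)peroxy]-2-methylpropanal | O=CC(C)(C)OOC(C)(C)OC
F8 | step 14 | (1S,3S,4S,6S)-4-{(4E)-6-[(2-methoxypropan-2-yl)peroxy]-6-methyl-3-oxohepta-1,4-dien-2-yl}-1-methyl-2-oxo-7-oxabicyclo[4.1.0]heptan-3-yl 3-methylbutanoate | C=C(C(=O)/C=C/C(C)(C)OOC(C)(C)OC)[C@@H]1C[C@@H]2O[C@]2(C)C(=O)[C@H]1OC(=O)CC(C)C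
F9 | step 1 | (S)-4-(tert-butyldimethylsilyloxy)cyclopent-2-en-1-one | O=C1C=C[C@@H](O[Si](C)(C)C(C)(C)C)C1
F10 | step 1 | (3S,4S)-4-(tert-butyldimethylsilyloxy)-1-(trimethylsilyloxy)-3-[1-(trimethylsilyl)ethenyl]cyclopent-1-ene | C=C([Si](C)(C)C)[C@@H]1[C@@H](O[Si](C)(C)C(C)(C)C)CC(O[Si](C)(C)C)=C1
F11 | step 1 | (2S,3S,4S)-4-(tert-butyldimethylsilyloxy)-2-hydroxy-3-[1-(trimethylsilyl)ethenyl]cyclopentan-1-one | C=C([Si](C)(C)C)[C@@H]1[C@@H](O[Si](C)(C)C(C)(C)C)CC(=O)[C@H]1O
F12 | step 1 | (2S,3R,4S)-2,4-bis(tert-butyldimethylsilyloxy)-3-[1-(trimethylsilyl)ethenyl]cyclopentan-1-one | C=C([Si](C)(C)C)[C@@H]1[C@@H](O[Si](C)(C)C(C)(C)C)CC(=O)[C@H]1O[Si](C)(C)C(C)(C)C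
F13 | step 1 | (4R,5S)-5-(tert-butyldimethylsilyloxy)-4-[1-(trimethylsilyl)ethenyl]cyclopent-2-en-1-one | C=C([Si](C)(C)C)[C@@H]1C=CC(=O)[C@H]1O[Si](C)(C)C(C)(C)C
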